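The earlier runs and the new flask come from a simulation with constants of no real substance.

In a one-step world, a single first-order step turns starting material into product, and the percent formed by a given time is the same at any charge. So before I run the flask at c(starting material) = 0.86 M, I ask how far the two earlier runs stand from that world.

| setting | amber | teal | flask |
|---|---|---|---|
| starting material | 1.2 M | 1.9 M | 0.86 M |
| remark | run made earlier | run made earlier |  |
| time |  |  | 15 d |

| amber: time / d | amber: product / % | teal: time / d | teal: product / % |
|---|---|---|---|
| 0.833 | 1.0 | 0.833 | 0.9 |
| 1.67 | 9.1 | 1.67 | 8.9 |
| 3.00 | 12.9 | 3.00 | 11.9 |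
| 5.00 | 11.8 | 5.00 | 11.1 |
| 10.0 | 1.5 | 10.0 | 3.4 |
| 20.0 | 1.6 | 20.0 | 0 |

(scatter of a reading: 1 percentage point)

1. time, not beyond 15 d, at which the flask holds most product
2. the amount of product, in percent of the starting material charged, at that time
3. earliest time at which at least nineteen twentieths of that best amount are there, in d
4. latest time at which they still are, in d

- the earlier runs were read with a standard deviation of 1 percentage point

I sum the amber product readings at 1.67 d, 3.00 d and 5.00 d and divide by the teal sum at the same times, so time drops out and leaves 1.06. Dividing its logarithm by that of the charge ratio gives the charge exponent, the power of the charge that the percent of product follows at a given time: −0.126. The two sums differ by 1.9 points, and that difference has a standard deviation of 2.4 points, so the exponent is zero within the scatter.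

Carried to the flask, it scales the amber reading at 3.00 d to 13.5 %. I let the exponent move height and not time, so I commit to a top near 3.00 d, and the result will test whether one number was enough. The forecast gives 13.2 % at 3.8 d, a window from 3.1 d to 4.6 d, and holds that “yield seems to depend little on concentration”; its top comes later than mine.

The flask gives 13.1 % at 3.17 d, with its window from 2.57 d to 3.93 d, so the top comes earlier than the forecast's, and the height lies 0.4 points below my scaled reading.

    intermediate A → intermediate B (k = 2.30 × 10⁻⁵ s⁻¹)
    starting material → intermediate A (k = 8.50 × 10⁻⁶ s⁻¹)
    starting material ⇌ dormant form (K = 1.60, k = 6.50 × 10⁻⁶ s⁻¹)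
    intermediate C ⇌ product (K = 1.00, k = 4.00 × 10⁻⁵ s⁻¹)
    intermediate C → decomposed reagent (k = 1.20 × 10⁻⁵ s⁻¹)
    intermediate B → intermediate C (k = 1.50 × 10⁻⁵ s⁻¹)

In the flask, intermediate C goes to decomposed reagent at 0.30 of its forward rate to product at 1.28 d, and at 0.30 of it at 15.0 d, so that ratio stands the same at both times. For the neighbour flask, of the same charge and read at 4.0 d, the exponent scales the mean of the amber readings at 3.00 d and 5.00 d to 12.9 %, and at that time that flask holds 12.3 % product.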